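If partner competes for substrate against losses that ignore it, then target over the other substrate lost should rise in step with partner, and two runs can test that.

common to all: substrate 0.50 M
- grey: partner 0.50 M; run made earlier
- green: partner 1.1 M; run made earlier
- flask: partner 0.750 M; time 2.5 d

| run | time / d | target / % | substrate / % |
|---|---|---|---|
| grey | 0.0278 | 14 | 34 |
| grey | 0.125 | 12 | 12 |
| grey | 0.625 | 2 | 0 |
| grey | 3.00 | 0 | 2 |
| green | 0.0278 | 28 | 28 |
| green | 0.125 | 24 | 12 |
| green | 0.625 | 5 | 0 |
| green | 3.00 | 1 | 0 |

(standard deviation of a reading: 1.5 percentage points)

- a reading or a percentage of target counts all its forms, free or not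
- a reading of substrate is of its free form alone

1. when, up to 2.5 d, the flask holds most target
2. the amount of target, in percent of the substrate charged, at that time
3. earliest time at which at least nineteen twentieths of that best amount are there
4. latest time at which they still are, in d

The grey and green runs charge the same substrate but differ in partner, so I compared them at their first reading. I counted whatever was neither free substrate nor target as the other loss. Target over that loss, per molar of partner, came to 0.538 L mol⁻¹ in the grey run and 0.579 L mol⁻¹ in the green run. With a scatter of 1.5 percentage points on a target reading of 14%, I took these as one reading, the partner factor, a selectivity factor held at this charge of substrate: 0.558 L mol⁻¹.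

So the flask, with 0.750 M of partner, should send 29.5% of lost substrate to target. But target fades later, as the grey run fell from 12% to 2% between 0.125 d and 0.625 d, so I looked early. At 0.0278 d the runs averaged 31.0% free substrate, which gave me 20.4% target by then, the figure I committed to, with the best expected soon after.

The forecast, in its words “The peak is broad”, set 21% at 0.065 d, with the window from 0.9 h to 0.105 d, and its time is later than the one my figure belongs to.

The flask gave 22.7% at 0.0515 d, with the window asked for running from 0.810 h to 0.0774 d.

    substrate + partner ⇌ target (K = 1.10 L mol⁻¹, k = 0.941 L mol⁻¹ h⁻¹)
    substrate → side product A (k = 0.456 h⁻¹)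
    2 substrate → side product B (k = 0.954 L mol⁻¹ h⁻¹)
    substrate + target ⇌ idle adduct, settled at all times (K = 5.50 L mol⁻¹)
    partner → decomposed reagent (k = 0.00814 h⁻¹)

At that best time the flask held 20.8% free substrate and 22.7% target, bound forms counted, so its factor came to 0.536 L mol⁻¹ against my 0.558 L mol⁻¹; its other loss includes substrate held in idle adduct. The neighbouring flask had 0.19 M of partner, so the factor gave it a share of 9.59% of lost substrate going to target. Scaling the flask's best by the two shares gave 7.38%. That neighbouring flask reached 7.21%.

(Readings and results are simulated on assumed constants, and the scatter is random.)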